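**Retrosynthetic overview**
- The target comes from its tetra-MOM ether by one global acetal cleavage.
- Key disconnection: the C3–C1' bond and the O1–C2 bond are cut together, giving an o-hydroxyaryl ynone and a (2R,3R)-iodo diol. A carbon radical adds to the alkyne and ring C closes in the same flask.
- The ynone comes from a ring A salicylaldehyde, ethynyl Grignard and a ring B aryl iodide (addition, Sonogashira coupling, MnO2).
- Both arenes come from resorcinol bis-MOM ether. Ring A: ortho-lithiation/prenylation, Ir C–H borylation/oxidation for the third oxygen, ortho-formylation. Ring B: iodination.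
- The iodo diol comes from methyl (S)-glycidate and homoprenyl Grignard (epoxy ketone), chelation-controlled MeMgBr addition (tertiary carbinol), then iodide opening. Rings A and B are bought as benzene rings; ring C is the only ring formed.

Assumption: the side chain read from the SMILES is 2S (secondary carbinol), 3R (tertiary carbinol); a one-flask sequence with successive additions counts as one step.

**Step 1**
Reactants: 1 resorcinol (benzene-1,3-diol)
Product: 2 1,3-bis(methoxymethoxy)benzene
Conditions: NaH (2.4 equiv), DMF, 0 °C; MOMCl (2.4 equiv), 0 °C → rt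
Reagents that add atoms: chloromethyl methyl ether (MOMCl), COCCl
Why: Williamson-type O-alkylation of the bis-phenoxide (MOM protection); the acetals later direct the ortho-lithiation and all leave together in the last step.

**Step 2**
Reactants: 2 1,3-bis(methoxymethoxy)benzene; 3 prenyl bromide (1-bromo-3-methylbut-2-ene)
Product: 5 1,3-bis(methoxymethoxy)-2-(3-methylbut-2-en-1-yl)benzene, via aryllithium 4 (not isolated)
Conditions: n-BuLi (1.1 equiv), THF, 0 °C → rt, 1 h; CuI (10 mol %), 3 (1.2 equiv), −78 °C → rt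
Reagents that add atoms: none
Why: Directed ortho-metalation at C2, which is activated by both MOM ethers, followed by copper-catalysed SN2 allylation at the unhindered CH2 of prenyl bromide.

**Step 3**
Reactants: 5 1,3-bis(methoxymethoxy)-2-(3-methylbut-2-en-1-yl)benzene
Product: 7 3,5-bis(methoxymethoxy)-4-(3-methylbut-2-en-1-yl)phenol, via arylboronate 6 (not isolated)
Conditions: [Ir(OMe)(cod)]2 (1.5 mol %), 4,4'-di-tert-butyl-2,2'-bipyridine (3 mol %), B2pin2 (0.55 equiv), THF, 80 °C; then aq. NaOH, 30% H2O2, 0 °C → rt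
Reagents that add atoms: hydrogen peroxide, OO
Why: Sterically controlled iridium-catalysed aromatic C–H borylation (Hartwig–Miyaura type) takes the only ring C–H without an ortho neighbour (para to prenyl), and oxidative C–B to C–O cleavage gives the phenol that becomes O1; the trisubstituted alkene is inert to alkaline peroxide.

**Step 4**
Reactants: 7 3,5-bis(methoxymethoxy)-4-(3-methylbut-2-en-1-yl)phenol
Product: 8 6-hydroxy-2,4-bis(methoxymethoxy)-3-(3-methylbut-2-en-1-yl)benzaldehyde
Conditions: MgCl2 (2 equiv), Et3N (4 equiv), (CH2O)n (6 equiv), MeCN, reflux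
Reagents that add atoms: paraformaldehyde (as formaldehyde), C=O
Why: Hofsløkken–Skattebøl magnesium-phenoxide ortho-formylation; the two positions ortho to OH are equivalent, and the basic medium spares the MOM ethers and the prenyl group.

**Step 5**
Reactants: 8 6-hydroxy-2,4-bis(methoxymethoxy)-3-(3-methylbut-2-en-1-yl)benzaldehyde
Product: 9 2-(1-hydroxyprop-2-yn-1-yl)-3,5-bis(methoxymethoxy)-4-(3-methylbut-2-en-1-yl)phenol (racemic)
Conditions: HC≡CMgBr (3 equiv), THF, 0 °C → rt; aq. NH4Cl, neutral work-up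
Reagents that add atoms: ethynylmagnesium bromide, C#C[Mg]Br
Why: Grignard 1,2-addition to the aldehyde (the first equivalent only deprotonates the phenol); the carbinol centre is racemic and is removed by oxidation in step 8.

**Step 6**
Reactants: 2 1,3-bis(methoxymethoxy)benzene
Product: 10 1-iodo-2,4-bis(methoxymethoxy)benzene
Conditions: NIS (1.05 equiv), MeCN, 0 °C → rt, dark
Reagents that add atoms: N-iodosuccinimide, O=C1CCC(=O)N1I
Why: Electrophilic aromatic iodination at C4 (para to one acetal oxygen, ortho to the other); C2 is too hindered.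

**Step 7**
Reactants: 9 2-(1-hydroxyprop-2-yn-1-yl)-3,5-bis(methoxymethoxy)-4-(3-methylbut-2-en-1-yl)phenol; 10 1-iodo-2,4-bis(methoxymethoxy)benzene
Product: 11 2-{3-[2,4-bis(methoxymethoxy)phenyl]-1-hydroxyprop-2-yn-1-yl}-3,5-bis(methoxymethoxy)-4-(3-methylbut-2-en-1-yl)phenol (racemic)
Conditions: PdCl2(PPh3)2 (3 mol %), CuI (5 mol %), Et3N/THF 1:1, rt
Reagents that add atoms: none
Why: Sonogashira coupling of the terminal alkyne with the aryl iodide under mild basic conditions that tolerate the free phenol and the acid-sensitive benzylic carbinol.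

**Step 8**
Reactants: 11 2-{3-[2,4-bis(methoxymethoxy)phenyl]-1-hydroxyprop-2-yn-1-yl}-3,5-bis(methoxymethoxy)-4-(3-methylbut-2-en-1-yl)phenol
Product: 12 3-[2,4-bis(methoxymethoxy)phenyl]-1-[6-hydroxy-2,4-bis(methoxymethoxy)-3-(3-methylbut-2-en-1-yl)phenyl]prop-2-yn-1-one
Conditions: activated MnO2 (15 equiv), CH2Cl2, rt
Reagents that add atoms: none
Why: Chemoselective MnO2 oxidation of the benzylic–propargylic alcohol; the o-hydroxyaryl ynone is held by an O–H···O=C hydrogen bond and can be isolated under neutral conditions, and only the hydroxyl para to prenyl is free, which fixes the 6-prenyl regiochemistry of the later ring closure.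

**Step 9**
Reactants: 13 methyl (2S)-oxirane-2-carboxylate (methyl (S)-glycidate); 14 5-bromo-2-methylpent-2-ene
Product: 17 5-methyl-1-[(2S)-oxiran-2-yl]hex-4-en-1-one, via Grignard reagent 15 (not isolated), via Weinreb amide 16 (not isolated)
Conditions: 13, MeNH(OMe)·HCl (1.2 equiv), i-PrMgCl (2.4 equiv), THF, −20 °C, 30 min; then 15 (1.5 equiv, from 14, Mg, THF, rt), −20 → 0 °C; aq. NH4Cl
Reagents that add atoms: none
Why: Magnesium-amide aminolysis of the ester gives the Weinreb amide in situ, and Grignard addition stops at the ketone through the chelated tetrahedral intermediate (Weinreb ketone synthesis); the oxirane stereocentre is not touched.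

**Step 10**
Reactants: 17 5-methyl-1-[(2S)-oxiran-2-yl]hex-4-en-1-one
Product: 19 (2R,3R)-1-iodo-3,7-dimethyloct-6-ene-2,3-diol, via epoxy alcohol 18 (not isolated)
Conditions: MeMgBr (1.3 equiv), THF, −78 °C; then AcOH (4 equiv), LiI (2.5 equiv), −78 °C → rt
Reagents that add atoms: methylmagnesium bromide, C[Mg]Br; lithium iodide, [Li+].[I-]
Why: Cram-chelate-controlled Grignard addition (Mg bridges C=O and the oxirane oxygen, methyl enters anti to the oxirane CH2) sets the R tertiary carbinol, and the acetic acid quench at −78 °C prevents Payne migration before iodide opens the epoxide by SN2 at the terminal CH2; the secondary C–O bond is kept, and its descriptor changes from S to R only because iodine raises the CIP rank of C1.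

**Step 11**
Reactants: 12 3-[2,4-bis(methoxymethoxy)phenyl]-1-[6-hydroxy-2,4-bis(methoxymethoxy)-3-(3-methylbut-2-en-1-yl)phenyl]prop-2-yn-1-one; 19 (2R,3R)-1-iodo-3,7-dimethyloct-6-ene-2,3-diol
Product: 21 2-[2,4-bis(methoxymethoxy)phenyl]-3-[(2S,3R)-2,3-dihydroxy-3,7-dimethyloct-6-en-1-yl]-5,7-bis(methoxymethoxy)-6-(3-methylbut-2-en-1-yl)-4H-chromen-4-one, via vinyl iodide 20 (not isolated)
Conditions: 19 (1.8 equiv), Mn2(CO)10 (10 mol %), NaHCO3 (3 equiv), PhCF3 (0.3 M in 12), 456 nm LEDs, 25 °C; then 50 °C, dark, 1 h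
Reagents that add atoms: none
Why: Proposed new method: an iodine-atom-transfer radical addition/annulation in which light cleaves Mn2(CO)10 to Mn(CO)5 radicals that abstract iodine from primary iodide 19, the β-hydroxyalkyl radical adds to the alkyne carbon next to C=O of 12 (the regiochemistry seen when alkyl radicals add to 3-arylpropiolates and 1,3-diaryl ynones, giving the aryl-stabilised vinyl radical), the vinyl radical takes iodine back from Mn(CO)5I or 19, and the hydrogen-bonded phenol displaces iodide from β-iodoenone 20 by 6-endo addition–elimination to close ring C (the side-chain OH would need a disfavoured 5-endo closure); a competing O–H to vinyl-radical hydrogen transfer leads through phenoxyl 6-endo closure and loss of HI to the same flavone; the closest known reaction types are Mn2(CO)10/visible-light atom-transfer addition of alkyl iodides to alkynes, radical alkylation–annulation of aryl alkynoates and base closure of o-hydroxyaryl β-halovinyl ketones to chromones; both stereocentres are spectators because the radical sits at C1 and no bond at C2 or C3 of the chain is broken.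

**Step 12**
Reactants: 21 2-[2,4-bis(methoxymethoxy)phenyl]-3-[(2S,3R)-2,3-dihydroxy-3,7-dimethyloct-6-en-1-yl]-5,7-bis(methoxymethoxy)-6-(3-methylbut-2-en-1-yl)-4H-chromen-4-one
Product: 22 2-(2,4-dihydroxyphenyl)-3-[(2S,3R)-2,3-dihydroxy-3,7-dimethyloct-6-en-1-yl]-5,7-dihydroxy-6-(3-methylbut-2-en-1-yl)-4H-chromen-4-one
Conditions: 3 M aq. HCl/MeOH 1:4, 40 °C, followed by TLC, NaHCO3 quench
Reagents that add atoms: none
Why: Acid-catalysed acetal exchange with methanol (MOM solvolysis) frees the four phenols; the dilute acid and low temperature are chosen to stay below the threshold for prenyl–phenol chroman formation and for cyclisation of the tertiary alcohol onto the distal alkene, and no stereocentre is ionised.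

**Compound list**
1 | resorcinol (benzene-1,3-diol) | Oc1cccc(O)c1 | starting material
2 | 1,3-bis(methoxymethoxy)benzene | COCOc1cccc(OCOC)c1 | intermediate
3 | prenyl bromide (1-bromo-3-methylbut-2-ene) | CC(C)=CCBr | starting material
4 | [2,6-bis(methoxymethoxy)phenyl]lithium | [Li]c1c(OCOC)cccc1OCOC | intermediate
5 | 1,3-bis(methoxymethoxy)-2-(3-methylbut-2-en-1-yl)benzene | CC(C)=CCc1c(OCOC)cccc1OCOC | intermediate
6 | 2-[3,5-bis(methoxymethoxy)-4-(3-methylbut-2-en-1-yl)phenyl]-4,4,5,5-tetramethyl-1,3,2-dioxaborolane | CC(C)=CCc1c(OCOC)cc(cc1OCOC)B1OC(C)(C)C(C)(C)O1 | intermediate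
7 | 3,5-bis(methoxymethoxy)-4-(3-methylbut-2-en-1-yl)phenol | CC(C)=CCc1c(OCOC)cc(O)cc1OCOC | intermediate
8 | 6-hydroxy-2,4-bis(methoxymethoxy)-3-(3-methylbut-2-en-1-yl)benzaldehyde | CC(C)=CCc1c(OCOC)cc(O)c(C=O)c1OCOC | intermediate
9 | 2-(1-hydroxyprop-2-yn-1-yl)-3,5-bis(methoxymethoxy)-4-(3-methylbut-2-en-1-yl)phenol (racemic) | CC(C)=CCc1c(OCOC)cc(O)c(C(O)C#C)c1OCOC | intermediate
10 | 1-iodo-2,4-bis(methoxymethoxy)benzene | COCOc1ccc(I)c(OCOC)c1 | intermediate
11 | 2-{3-[2,4-bis(methoxymethoxy)phenyl]-1-hydroxyprop-2-yn-1-yl}-3,5-bis(methoxymethoxy)-4-(3-methylbut-2-en-1-yl)phenol (racemic) | CC(C)=CCc1c(OCOC)cc(O)c(C(O)C#Cc2ccc(OCOC)cc2OCOC)c1OCOC | intermediate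
12 | 3-[2,4-bis(methoxymethoxy)phenyl]-1-[6-hydroxy-2,4-bis(methoxymethoxy)-3-(3-methylbut-2-en-1-yl)phenyl]prop-2-yn-1-one | CC(C)=CCc1c(OCOC)cc(O)c(C(=O)C#Cc2ccc(OCOC)cc2OCOC)c1OCOC | intermediate
13 | methyl (2S)-oxirane-2-carboxylate | COC(=O)[C@@H]1CO1 | starting material
14 | 5-bromo-2-methylpent-2-ene | CC(C)=CCCBr | starting material
15 | (4-methylpent-3-en-1-yl)magnesium bromide | CC(C)=CCC[Mg]Br | intermediate
16 | (2S)-N-methoxy-N-methyloxirane-2-carboxamide | CON(C)C(=O)[C@@H]1CO1 | intermediate
17 | 5-methyl-1-[(2S)-oxiran-2-yl]hex-4-en-1-one | CC(C)=CCCC(=O)[C@@H]1CO1 | intermediate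
18 | (2R)-6-methyl-2-[(2S)-oxiran-2-yl]hept-5-en-2-ol | CC(C)=CCC[C@@](C)(O)[C@@H]1CO1 | intermediate
19 | (2R,3R)-1-iodo-3,7-dimethyloct-6-ene-2,3-diol | CC(C)=CCC[C@@](C)(O)[C@@H](O)CI | intermediate
20 | 3-[2,4-bis(methoxymethoxy)phenyl]-2-[(2S,3R)-2,3-dihydroxy-3,7-dimethyloct-6-en-1-yl]-1-[6-hydroxy-2,4-bis(methoxymethoxy)-3-(3-methylbut-2-en-1-yl)phenyl]-3-iodoprop-2-en-1-one (E/Z mixture) | CC(C)=CCC[C@@](C)(O)[C@@H](O)CC(C(=O)c1c(O)cc(OCOC)c(CC=C(C)C)c1OCOC)=C(I)c1ccc(OCOC)cc1OCOC | intermediate
21 | 2-[2,4-bis(methoxymethoxy)phenyl]-3-[(2S,3R)-2,3-dihydroxy-3,7-dimethyloct-6-en-1-yl]-5,7-bis(methoxymethoxy)-6-(3-methylbut-2-en-1-yl)-4H-chromen-4-one | CC(C)=CCC[C@@](C)(O)[C@@H](O)Cc1c(-c2ccc(OCOC)cc2OCOC)oc2cc(OCOC)c(CC=C(C)C)c(OCOC)c2c1=O | intermediate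
22 | 2-(2,4-dihydroxyphenyl)-3-[(2S,3R)-2,3-dihydroxy-3,7-dimethyloct-6-en-1-yl]-5,7-dihydroxy-6-(3-methylbut-2-en-1-yl)-4H-chromen-4-one | CC(C)=CCC[C@@](C)(O)[C@@H](O)Cc1c(-c2ccc(O)cc2O)oc2cc(O)c(CC=C(C)C)c(O)c2c1=O | target

**Count**
Total steps: 12. Longest linear sequence: 9 steps (1, 2, 3, 4, 5, 7, 8, 11, 12).

**Three steps most likely to fail**

Step 11 (new radical annulation). The risks are: ionic closure of 12 to the 3-unsubstituted flavone before the radical arrives, 6-exo cyclisation of the radical onto its own distal alkene (about 10^4 per second, hence the high concentration and excess of 19), and addition at the wrong alkyne carbon. The fallback sets out from 12 and comes back at 21. DMAP (cat.) in DMF at rt closes 12 by 6-endo oxa-Michael addition to 2-[2,4-bis(methoxymethoxy)phenyl]-5,7-bis(methoxymethoxy)-6-(3-methylbut-2-en-1-yl)-4H-chromen-4-one F1. Lithiation at C3 with LDA in THF at −78 °C and an I2 quench gives 2-[2,4-bis(methoxymethoxy)phenyl]-3-iodo-5,7-bis(methoxymethoxy)-6-(3-methylbut-2-en-1-yl)-4H-chromen-4-one F2. A nickel-catalysed reductive cross-electrophile coupling of F2 with iodide 19 (NiI2, 4,4'-di-tert-butyl-2,2'-bipyridine, Mn powder, NaI, DMPU, 40 °C), in which the alkyl radical from 19 is captured at nickel, then gives 21.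

Step 9 (one-flask ester to epoxy ketone). The oxirane may be opened by chloride during the magnesium-amide stage, and 16 and 17 are small and water-soluble. The fallback sets out from 14 (as its Grignard reagent 15) and comes back at 17. Addition of 15 to acrolein (THF, −78 °C) gives racemic 7-methylocta-1,6-dien-3-ol F3. Sharpless kinetic-resolution epoxidation (Ti(OiPr)4, D-(−)-diisopropyl tartrate, t-BuOOH, 4 Å sieves, CH2Cl2, −20 °C, stopped near 50% conversion) epoxidises the R alcohol to the erythro product (1R)-5-methyl-1-[(2S)-oxiran-2-yl]hex-4-en-1-ol F4; the distal alkene is not allylic to an OH and is left alone. Dess–Martin oxidation of F4 gives 17.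

Step 12 (global MOM removal). Acid may cyclise the prenyl group onto a neighbouring phenol or the tertiary alcohol onto the distal alkene. The fallback sets out from 12 and comes back at 22. Compound 12 is taken to the 3-iodoflavone F2 as described for step 11. The MOM groups are removed there (3 M HCl/MeOH, 40 °C), before any diol or second alkene is present, to give 2-(2,4-dihydroxyphenyl)-5,7-dihydroxy-3-iodo-6-(3-methylbut-2-en-1-yl)-4H-chromen-4-one F5. The same nickel/manganese radical cross-coupling with 19 then gives 22 directly, so the finished side chain never meets acid.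

**Further compounds**
F1 | step 11 | 2-[2,4-bis(methoxymethoxy)phenyl]-5,7-bis(methoxymethoxy)-6-(3-methylbut-2-en-1-yl)-4H-chromen-4-one | COCOc1ccc(-c2cc(=O)c3c(OCOC)c(CC=C(C)C)c(OCOC)cc3o2)c(OCOC)c1
F2 | step 11 | 2-[2,4-bis(methoxymethoxy)phenyl]-3-iodo-5,7-bis(methoxymethoxy)-6-(3-methylbut-2-en-1-yl)-4H-chromen-4-one | COCOc1ccc(-c2oc3cc(OCOC)c(CC=C(C)C)c(OCOC)c3c(=O)c2I)c(OCOC)c1
F3 | step 9 | 7-methylocta-1,6-dien-3-ol (racemic) | CC(C)=CCCC(O)C=C
F4 | step 9 | (1R)-5-methyl-1-[(2S)-oxiran-2-yl]hex-4-en-1-ol | CC(C)=CCC[C@@H](O)[C@@H]1CO1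
F5 | step 12 | 2-(2,4-dihydroxyphenyl)-5,7-dihydroxy-3-iodo-6-(3-methylbut-2-en-1-yl)-4H-chromen-4-one | CC(C)=CCc1c(O)cc2oc(-c3ccc(O)cc3O)c(I)c(=O)c2c1O
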